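The vessel is a stirred flask of constant volume in which Z lies as a solid with none of it in solution at the start, and the thing to watch on a repeat is how much Q is still there when Z has finished with it.

| setting | delta | gamma | epsilon | eta | Friday's | Saturday's | Sunday's |
|---|---|---|---|---|---|---|---|
| D | 0.0020 M | 0.0020 M | 0.0020 M | 0.0020 M | 0.0020 M | 0.0020 M (fed, over 2.5 min) | 0.0020 M |
| Q | 2 equiv | 1 equiv | 4 equiv | 2 equiv | 2.00 equiv | 2.00 equiv | 2.00 equiv (fed, over 2.5 min) |
| Z | 0.90 equiv | 0.90 equiv | 0.90 equiv | 0.45 equiv | 0.900 equiv | 0.900 equiv | 0.900 equiv |
| remark | run made earlier | run made earlier | run made earlier | run made earlier | everything together at the start | all else is in the flask from the start; the feed brings no volume worth counting | all else is in the flask from the start; the feed brings no volume worth counting |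
| time |  |  |  |  | 4.0 min | 4.0 min | 4.0 min |

- delta (time / min: E / %, J / %): 0.333: 61.4, 0.7; 0.667: 79.8, 0.4; 1.50: 93.0, 0; 4.00: 98.1, 0.2
- gamma (time / min: E / %, J / %): 0.833: 54.5, 2.2; 1.50: 61.5, 2.7; 2.50: 64.1, 5.1; 3.00: 63.3, 6.2
- epsilon (time / min: E / %, J / %): 0.417: 91.1, 0; 1.00: 99.5, 0; 2.00: 99.7, 0; 3.00: 100.2, 0.2
- eta (time / min: E / %, J / %): 0.250: 52.5, 0.6; 0.667: 80.2, 0.1; 1.33: 92.5, 0.3; 3.00: 98.9, 0

(scatter of a reading: 0.3 percentage points)

- given per volume of solution although it is solid: Z
- at the start none of Z is in solution

- which flask leads in amount of E, in percent of the D charged ("all alike" within 1.5 percentage points) (Friday's / Saturday's / Sunday's / all alike)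
- how much E is there at the end, in percent of the D charged: Friday's
- how much E is there at the end, in percent of the D charged: Saturday's
- how much E is there at the end, in percent of the D charged: Sunday's

I built the ladder rung by rung. The first epsilon reading gave me, as a reading, a pseudo-first-order constant for D of 1.45 min⁻¹ per equivalent of Q, so with Q held at 2.00 equiv the half-life of D is 0.239 min. In the gamma run E stood at 64.1% after 2.50 min and at 63.3% after 3.00 min, so E had stopped rising there, and I took Z to be consuming Q, one for one, which is my assumption. The lowest rung follows from that balance. I call the Q surplus 0.100 equiv, the Q charge less one equivalent for D and one per equivalent of Z. In a flask with its whole charge in and its Z all reacted with Q, the Q left equals the surplus plus the D left, with J counted as negligible. As D thins out, its half-life tends to 4.78 min, far longer than on the first rung. A feed ending at 2.5 min leaves a tail of 1.50 min, shorter than that half-life. So I expected Friday's, the delta recipe again, near the delta reading of 98.1%, with both fed flasks behind it, though this gave me no figure for them.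

The forecast said Friday's would lead, with 98.1% (97.4% to 98.7%), and gave Saturday's 91.5% (86.5% to 95.5%) and Sunday's 91.5% (85% to 96%), reasoning that “Feeding D delays its reaction while Z keeps destroying Q”.

Friday's gave 97.9%, Saturday's 87.1% and Sunday's 89.4%. Saturday's feed shortened to 0.250 min gave 97.5%. At 4.00 min Saturday's held Z 0%, D 12.9% and Q 11.4%, each of its own charge, which is 0.228 equiv of Q against the 0.229 equiv that surplus plus D gives.

    Z ⇌ G, rate k1*(cs1 - [G]) while solid is left; crystals form when [G] > cs1 (solubility = 0.490 mM, k = 0.0260 s⁻¹)
    Q + G → X (k = 120 L mol⁻¹ s⁻¹)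
    D + Q → E (k = 15.0 L mol⁻¹ s⁻¹)
    D + G ⇌ J (K = 460 L mol⁻¹, k = 140 L mol⁻¹ s⁻¹)

Saturday's flask with 5.00 equiv of Q has a surplus of 3.10 equiv, which is 62.0% of its charge, and a tail half-life of 0.154 min, far shorter than its tail. Computed, it held Q 62.0% and D 0% at 4.00 min, with E >99.9%.

The runs stem from a simulated flask for substances that don't exist; noise was put on by code.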